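**Retrosynthetic overview**
1. Target ⇒ second aryl–CH bond: hydroarylation of an ortho-hydroxystyrene (ring B carrying an (E)-3-methylbut-1-enyl group) by 3-prenyl-2,4,6-trihydroxyacetophenone (ring A) through an ortho-quinone methide.
2. The styrene ⇒ ring B carbon–alkenyl carbon bond, two natively nucleophilic carbons: ring B is used as an enolonium equivalent (its phenyliodonium ylide) and coupled with an (E)-alkenylboronate under palladium.
3. Alkenylboronate ⇒ 3-methylbut-1-yne + pinacolborane; prenylated monomer ⇒ 2,4,6-trihydroxyacetophenone + prenyl bromide.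
4. No ring is formed: both benzene rings come intact from 2,4,6-trihydroxyacetophenone, and one prenylated monomer supplies ring A and ring B.

Assumption: the target has no stereocentre (the bridging methine carries two identical aryl groups) and no stereogenic alkene, so it is achiral and the compound itself is the only stereoisomer.

**Step 1**
Reactants: 1 1-(2,4,6-trihydroxyphenyl)ethan-1-one (2,4,6-trihydroxyacetophenone); 2 1-bromo-3-methylbut-2-ene (prenyl bromide)
Product: 3 1-[2,4,6-trihydroxy-3-(3-methylbut-2-en-1-yl)phenyl]ethan-1-one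
Conditions: 2 (0.9 equiv), 10% aq KOH (1.0 equiv), 0 °C, 2 h; then 1 M HCl
Reagents that add atoms: none
Why: Phenolate C-alkylation: in water the soft, ambident anion of this vinylogous acid reacts with the allylic bromide mainly at a ring carbon, and the substoichiometric bromide limits dialkylation (both free positions are equivalent, so only one mono-C-prenyl isomer forms).

**Step 2**
Reactants: 4 3-methylbut-1-yne; 5 4,4,5,5-tetramethyl-1,3,2-dioxaborolane (pinacolborane)
Product: 6 4,4,5,5-tetramethyl-2-[(E)-3-methylbut-1-en-1-yl]-1,3,2-dioxaborolane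
Conditions: Cp2Zr(H)Cl (5 mol%), Et3N (10 mol%), neat, sealed tube, 60 °C, 16 h
Reagents that add atoms: none
Why: Zirconium-catalysed alkyne hydroboration: syn, anti-Markovnikov addition of B–H to the terminal alkyne gives only the E-alkenylboronate.

**Step 3**
Reactants: 3 1-[2,4,6-trihydroxy-3-(3-methylbut-2-en-1-yl)phenyl]ethan-1-one; 7 (diacetoxyiodo)benzene, PhI(OAc)2; 6 4,4,5,5-tetramethyl-2-[(E)-3-methylbut-1-en-1-yl]-1,3,2-dioxaborolane
Product: 9 1-{2,4,6-trihydroxy-3-[(E)-3-methylbut-1-en-1-yl]-5-(3-methylbut-2-en-1-yl)phenyl}ethan-1-one, via phenyliodonium ylide 8 (not isolated)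
Conditions: 7 (1.0 equiv), K2CO3 (2.2 equiv), MeOH, −10 °C, 30 min, dark; then 6 (1.3 equiv), Pd(OAc)2 (5 mol%), [HP(t-Bu)3]BF4 (10 mol%), K2CO3 (2 equiv), DME–H2O 4:1, 20 °C, 4 h, Ar; pH 5 phosphate work-up, 9 used crude
Reagents that add atoms: none
Why: Proposed new method: the acylphloroglucinol is a cyclic vinylogous β-triketone whose enolate should bond to trivalent iodine at its only unsubstituted ring carbon and lose that proton to give the zwitterionic ylide 8, as cyclic 1,3-diones, 4-hydroxycoumarins and hydroxyquinones do; this turns the normally nucleophilic enol carbon into an electrophile (enolonium equivalent), zerovalent palladium inserts into its C–I bond with loss of iodobenzene at room temperature, and transmetalation from 6 followed by reductive elimination joins the two natively nucleophilic carbons with retention of the E geometry; the closest known reaction type is the Suzuki–Miyaura coupling of phenyliodonium ylides of 4-hydroxycoumarin and 2-hydroxy-1,4-naphthoquinone with boronic acids.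

**Step 4**
Reactants: 9 1-{2,4,6-trihydroxy-3-[(E)-3-methylbut-1-en-1-yl]-5-(3-methylbut-2-en-1-yl)phenyl}ethan-1-one; 3 1-[2,4,6-trihydroxy-3-(3-methylbut-2-en-1-yl)phenyl]ethan-1-one
Product: 10 1,1'-{(3-methylbutane-1,1-diyl)bis[2,4,6-trihydroxy-5-(3-methylbut-2-en-1-yl)-3,1-phenylene]}bis(ethan-1-one)
Conditions: 3 (1.2 equiv), (PhO)2P(O)OH (10 mol%), CH2Cl2, 25 °C, 6 h
Reagents that add atoms: none
Why: Brønsted acid-catalysed hydroarylation of an ortho-hydroxystyrene: protonation at the alkene carbon remote from the ring gives the ortho-quinone methide of ring B, and the single free ring carbon of 3 adds to its benzylic carbon in a Friedel–Crafts/Michael sense; the new methine bears two identical aryl groups and is not a stereocentre, and the mild acid leaves the prenyl groups alone.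

**Compound list**
1 | 1-(2,4,6-trihydroxyphenyl)ethan-1-one (2,4,6-trihydroxyacetophenone) | CC(=O)c1c(O)cc(O)cc1O | starting material
2 | 1-bromo-3-methylbut-2-ene (prenyl bromide) | CC(C)=CCBr | starting material
3 | 1-[2,4,6-trihydroxy-3-(3-methylbut-2-en-1-yl)phenyl]ethan-1-one | CC(=O)c1c(O)cc(O)c(CC=C(C)C)c1O | intermediate
4 | 3-methylbut-1-yne | CC(C)C#C | starting material
5 | 4,4,5,5-tetramethyl-1,3,2-dioxaborolane (pinacolborane) | CC1(C)OBOC1(C)C | starting material
6 | 4,4,5,5-tetramethyl-2-[(E)-3-methylbut-1-en-1-yl]-1,3,2-dioxaborolane | CC(C)/C=C/B1OC(C)(C)C(C)(C)O1 | intermediate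
7 | (diacetoxyiodo)benzene, PhI(OAc)2 | CC(=O)OI(OC(C)=O)c1ccccc1 | starting material
8 | 2-acetyl-3,5-dihydroxy-4-(3-methylbut-2-en-1-yl)-6-(phenyliodonio)phenolate, the phenyliodonium ylide of 3 | CC(=O)c1c(O)c(CC=C(C)C)c(O)c([I+]c2ccccc2)c1[O-] | intermediate
9 | 1-{2,4,6-trihydroxy-3-[(E)-3-methylbut-1-en-1-yl]-5-(3-methylbut-2-en-1-yl)phenyl}ethan-1-one | CC(=O)c1c(O)c(CC=C(C)C)c(O)c(/C=C/C(C)C)c1O | intermediate
10 | 1,1'-{(3-methylbutane-1,1-diyl)bis[2,4,6-trihydroxy-5-(3-methylbut-2-en-1-yl)-3,1-phenylene]}bis(ethan-1-one); achiral | CC(=O)c1c(O)c(CC=C(C)C)c(O)c(C(CC(C)C)c2c(O)c(CC=C(C)C)c(O)c(C(C)=O)c2O)c1O | target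

**Totals**
Total step count: 4. Longest linear sequence: 3 steps (1 → 3 → 9 → 10); step 2 is a one-step side branch.

**Steps most likely to fail, with fallbacks**

Step 3 (the polarity-reversed coupling). The trivalent iodine reagent may attack the prenyl alkene or over-oxidise the very electron-rich ring of 3, and the ylide may rearrange before palladium intercepts it. The fallback moves the coupling ahead of prenylation so that no alkene is present during the oxidation. It sets out from 1: treatment with 7 (K2CO3, MeOH, −10 °C) forms in the flask 2-acetyl-3,5-dihydroxy-6-(phenyliodonio)phenolate F2. This is coupled with 6 (Pd(OAc)2, [HP(t-Bu)3]BF4, K2CO3, DME–H2O, 20 °C) to give 1-{2,4,6-trihydroxy-3-[(E)-3-methylbut-1-en-1-yl]phenyl}ethan-1-one F3. C-Prenylation of F3 at its one remaining ring position with 2 (10% aq KOH, 0 °C) then comes back to the route at 9.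

Step 4 (hydroarylation). The acid may instead close a prenyl group onto a neighbouring phenol (chroman formation), or the quinone methide may be trapped too slowly. The fallback separates quinone methide formation from the C–C bond formation and makes the latter base-mediated. It sets out from 9: 4-methylbenzenesulfinic acid, made in the flask from sodium 4-methylbenzenesulfinate and HCO2H (CH2Cl2–H2O, 20 °C), adds to the styrene to give racemic 1-{2,4,6-trihydroxy-3-[3-methyl-1-(4-methylbenzenesulfonyl)butyl]-5-(3-methylbut-2-en-1-yl)phenyl}ethan-1-one F4. With K2CO3 and 3 in CH2Cl2 at 20 °C, F4 eliminates sulfinate to the ortho-quinone methide, which the anion of 3 captures at carbon, coming back to the route at 10.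

Step 1 (mono-C-prenylation). Competing O-alkylation and double C-alkylation usually keep the yield modest. The fallback goes through the oxygen. It sets out from 1: alkylation of the most acidic, non-chelated 4-hydroxyl with 2 (K2CO3, acetone, 56 °C) gives 1-[2,6-dihydroxy-4-(3-methylbut-2-en-1-yloxy)phenyl]ethan-1-one F1. Heating F1 with MgSiO3 (Florisil) in toluene at 110 °C induces a 1,3-shift of the prenyl group from oxygen to the adjacent ring carbon, coming back to the route at 3.

**Further compounds**
F1 | step 1 | 1-[2,6-dihydroxy-4-(3-methylbut-2-en-1-yloxy)phenyl]ethan-1-one | CC(=O)c1c(O)cc(OCC=C(C)C)cc1O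
F2 | step 3 | 2-acetyl-3,5-dihydroxy-6-(phenyliodonio)phenolate | CC(=O)c1c(O)cc(O)c([I+]c2ccccc2)c1[O-]
F3 | step 3 | 1-{2,4,6-trihydroxy-3-[(E)-3-methylbut-1-en-1-yl]phenyl}ethan-1-one | CC(=O)c1c(O)cc(O)c(/C=C/C(C)C)c1O
F4 | step 4 | racemic 1-{2,4,6-trihydroxy-3-[3-methyl-1-(4-methylbenzenesulfonyl)butyl]-5-(3-methylbut-2-en-1-yl)phenyl}ethan-1-one | CC(=O)c1c(O)c(CC=C(C)C)c(O)c(C(CC(C)C)S(=O)(=O)c2ccc(C)cc2)c1O
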